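**Plan**

- Retrosynthesis: the diene side chain is cut at C13–C14 (Stille) back to a C13 methyl ketone. C9–C11 and C8–O are cut back to a ring-B C8=C9 alkene (ene reaction with but-3-en-2-one, then carbonyl-assisted oxymercuration). The C6 acetate is traced to a C6 acetyl group (Baeyer–Villiger).
- Enabling feature: the decalin then holds a cyclohexene retron in ring B (C5–C6–C7–C8=C9–C10, acyl on C6) whose bond C5–C10 is the fusion bond shared with ring A. Cutting C5–C10 and C6–C7 opens both rings to an acyclic (E,E)-trienone with C1–C4 as the tether.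
- Forward order: methacrolein → symmetric dienol → Johnson–Claisen (E-diene) → asymmetric aldol (C3 and quaternary C4) → enone → intramolecular Diels–Alder closing rings B and A together → Baeyer–Villiger → side chain.
- Stereochemistry: C3 comes from the reagent-controlled aldol. C5, C6 and C10 come from the endo, chair-tethered cycloaddition relayed from C3. C9 comes from attack anti to the angular methyl, and C8 from ring-enforced cis delivery of oxygen.

Key step: step 8

Remark: labdane numbering (C1–C20) is used for locants. The N-tosyl-L-valine-derived oxazaborolidinone of step 4 is assumed to give the (3R) aldol; if the sense of induction proves opposite, the D-valine promoter is used.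

**Route**

Step 1
Reactants: 1 methacrolein; 2 isopropenylmagnesium bromide
Product: 3 2,4-dimethylpenta-1,4-dien-3-ol
Conditions: THF, −78 → 0 °C; aq. NH4Cl
Reagents that add atoms: none
Why: Grignard 1,2-addition of the alkenyl nucleophile to the enal carbonyl should give the symmetrical bis-allylic carbinol, which has no stereocentre.

Step 2
Reactants: 3 2,4-dimethylpenta-1,4-dien-3-ol; 4 triethyl orthoacetate
Product: 6 ethyl (4E)-4,6-dimethylhepta-4,6-dienoate, via ketene acetal 5 (not isolated)
Conditions: EtCO2H (cat.), 140 °C, EtOH distilled off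
Reagents that add atoms: none
Why: Johnson–Claisen rearrangement through a chair transition state with the remaining isopropenyl group equatorial should give the (E)-trisubstituted alkene (chain trans to the isopropenyl group), and the two identical allyl arms exclude a regiochemical issue.

Step 3
Reactants: 6 ethyl (4E)-4,6-dimethylhepta-4,6-dienoate
Product: 7 (4E)-4,6-dimethylhepta-4,6-dienal
Conditions: i-Bu2AlH (1.05 equiv), CH2Cl2, −78 °C; aq. potassium sodium tartrate
Reagents that add atoms: none
Why: Partial ester reduction at low temperature should stop at the aluminium hemiacetal, which releases the aldehyde on work-up.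

Step 4
Reactants: 7 (4E)-4,6-dimethylhepta-4,6-dienal; 8 1-methoxy-2-methyl-1-(trimethylsilyloxy)prop-1-ene
Product: 9 methyl (3R,6E)-3-hydroxy-2,2,6,8-tetramethylnona-6,8-dienoate
Conditions: N-tosyl-L-valine (1.1 equiv), BH3·THF (1.0 equiv), CH2Cl2, 0 °C → rt; then 7 and 8, −78 °C; pH 7 buffer, then 1 M HCl–THF
Reagents that add atoms: none
Why: Asymmetric Mukaiyama aldol reaction in which the chiral oxazaborolidinone binds the aldehyde and shields one carbonyl face, so the silyl ketene acetal should set C3 as (R) while creating the quaternary C4.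

Step 5
Reactants: 9 methyl (3R,6E)-3-hydroxy-2,2,6,8-tetramethylnona-6,8-dienoate
Product: 10 methyl (3R,6E)-3-[tert-butyl(dimethyl)silyl]oxy-2,2,6,8-tetramethylnona-6,8-dienoate
Conditions: t-BuMe2SiOTf, 2,6-lutidine, CH2Cl2, −78 → 0 °C
Reagents that add atoms: tert-butyldimethylsilyl trifluoromethanesulfonate, CC(C)(C)[Si](C)(C)OS(=O)(=O)C(F)(F)F
Why: Silyl triflate silylation of the hindered secondary alcohol blocks retro-aldol cleavage and gives an ether that is expected to survive every Lewis acid step that follows.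

Step 6
Reactants: 10 methyl (3R,6E)-3-[tert-butyl(dimethyl)silyl]oxy-2,2,6,8-tetramethylnona-6,8-dienoate
Product: 11 (3R,6E)-3-[tert-butyl(dimethyl)silyl]oxy-2,2,6,8-tetramethylnona-6,8-dienal
Conditions: i-Bu2AlH (1.1 equiv), toluene, −78 °C; aq. potassium sodium tartrate
Reagents that add atoms: none
Why: Partial reduction of the neopentyl ester, whose crowded tetrahedral aluminate should persist at −78 °C, should give the non-enolisable aldehyde.

Step 7
Reactants: 11 (3R,6E)-3-[tert-butyl(dimethyl)silyl]oxy-2,2,6,8-tetramethylnona-6,8-dienal; 12 dimethyl (2-oxopropyl)phosphonate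
Product: 13 (3E,6R,9E)-6-[tert-butyl(dimethyl)silyl]oxy-5,5,9,11-tetramethyldodeca-3,9,11-trien-2-one
Conditions: NaH, THF, 0 °C → rt
Reagents that add atoms: none
Why: Horner–Wadsworth–Emmons olefination of the non-enolisable aldehyde with the stabilised ketophosphonate anion should give the (E)-enone.

Step 8
Reactants: 13 (3E,6R,9E)-6-[tert-butyl(dimethyl)silyl]oxy-5,5,9,11-tetramethyldodeca-3,9,11-trien-2-one
Product: 14 1-[(1R,4aS,7R,8aS)-7-[tert-butyl(dimethyl)silyl]oxy-3,4a,8,8-tetramethyl-1,2,4a,5,6,7,8,8a-octahydronaphthalen-1-yl]ethan-1-one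
Conditions: Me2AlCl (1.1 equiv), CH2Cl2, −78 → −20 °C
Reagents that add atoms: none
Why: The Me2AlCl-complexed (E)-enone (C5=C6, acetyl on C6) adds across the diene C7=C8–C9=C10 in a concerted, asynchronous [4+2] cycloaddition whose more advanced bond is the ring-fusion bond C5–C10; the closest known reaction type is the Lewis acid-promoted intramolecular Diels–Alder reaction of terminally activated 1,7,9-decatrien-3-ones to trans-fused octalins. Ring B (C5–C6–C7–C8=C9–C10) closes by the cycloaddition itself and ring A (C10–C1–C2–C3–C4–C5) closes as the fused four-atom tether in a chair-like array with the acetyl group endo. C5 and C6 follow from the (E)-enone (suprafacial addition, H5 and acetyl cis), and C10 from the (E)-diene, which holds the tether outside and the methyl inside so that the endo-acetyl, anti-tether transition state puts the angular methyl trans to H5 and to the acetyl group. The absolute sense is relayed from C3, because the chair tether places the silyloxy group equatorial and therefore cis to the angular methyl. The step needs endo and facial selectivity: the first should be secured by Lewis acid coordination, the second by the equatorial preference of the C3 substituent next to the gem-dimethyl carbon, while the Thorpe–Ingold effect of C4 and the low temperature (no 1,5-hydrogen shift of the cis-methyl diene) favour cyclisation over side reactions.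

Step 9
Reactants: 14 1-[(1R,4aS,7R,8aS)-7-[tert-butyl(dimethyl)silyl]oxy-3,4a,8,8-tetramethyl-1,2,4a,5,6,7,8,8a-octahydronaphthalen-1-yl]ethan-1-one
Product: 15 (1R,4aS,7R,8aS)-7-[tert-butyl(dimethyl)silyl]oxy-3,4a,8,8-tetramethyl-1,2,4a,5,6,7,8,8a-octahydronaphthalen-1-yl acetate
Conditions: Me3SiOOSiMe3 (2 equiv), Me3SiOTf (0.2 equiv), CH2Cl2, −40 → −20 °C
Reagents that add atoms: bis(trimethylsilyl) peroxide, C[Si](C)(C)OO[Si](C)(C)C
Why: Baeyer–Villiger oxidation in which the silyl peroxide adds only to the silyl triflate-activated ketone and the secondary C6 migrates with retention, so the C6 acetate should form directly while the non-electrophilic peroxide leaves the C8=C9 alkene untouched.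

Step 10
Reactants: 15 (1R,4aS,7R,8aS)-7-[tert-butyl(dimethyl)silyl]oxy-3,4a,8,8-tetramethyl-1,2,4a,5,6,7,8,8a-octahydronaphthalen-1-yl acetate; 16 but-3-en-2-one
Product: 17 (3R,5S,6R,9S,10S)-3-[tert-butyl(dimethyl)silyl]oxy-13-oxo-14,15-dinorlabd-8(17)-en-6-yl acetate
Conditions: Me2AlCl (1.5 equiv), CH2Cl2, −78 → −20 °C
Reagents that add atoms: none
Why: Lewis acid-promoted ene reaction of the enone with the trisubstituted alkene, in which C9 attacks the enone terminus from the face anti to the axial angular methyl (Markovnikov cation at C8, then proton transfer from the C8 methyl), should set C9 with the side chain axial.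

Step 11
Reactants: 17 (3R,5S,6R,9S,10S)-3-[tert-butyl(dimethyl)silyl]oxy-13-oxo-14,15-dinorlabd-8(17)-en-6-yl acetate
Product: 20 (3R,5S,6R,8S,9R,10R)-3-[tert-butyl(dimethyl)silyl]oxy-8-hydroxy-13-oxo-14,15-dinorlabdan-6-yl acetate, via organomercurial ketal 18 (not isolated), via cyclic methyl ketal 19 (not isolated)
Conditions: Hg(OCOCF3)2, MeOH (5 equiv), CH2Cl2, −20 °C; NaBH4, aq. NaOH, 0 °C; then PPTS, acetone–H2O, rt
Reagents that add atoms: water, O
Why: Oxymercuration with carbonyl participation (Markovnikov, 6-exo) followed by demercuration and ketal hydrolysis should set C8, because the axial C9 chain can deliver its ketone oxygen only to the same face of C8, and the bridged mercurinium ion avoids a free C8 cation that could scramble C9.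

Step 12
Reactants: 20 (3R,5S,6R,8S,9R,10R)-3-[tert-butyl(dimethyl)silyl]oxy-8-hydroxy-13-oxo-14,15-dinorlabdan-6-yl acetate
Product: 21 (3R,5S,6R,8S,9R,10R)-3-[tert-butyl(dimethyl)silyl]oxy-8-hydroxy-13-(trifluoromethanesulfonyloxy)-14,15-dinorlabd-13(16)-en-6-yl acetate
Conditions: KN(SiMe3)2 (2.2 equiv), PhNTf2 (1.2 equiv, present from the start), THF, −78 °C
Reagents that add atoms: N-phenylbis(trifluoromethanesulfonimide), O=S(=O)(N(c1ccccc1)S(=O)(=O)C(F)(F)F)C(F)(F)F
Why: Kinetic enolisation of the methyl ketone at its methyl group by the bulky amide and O-sulfonylation should give the terminal enol triflate, the second equivalent of base carrying the hindered tertiary alcohol as its unreactive alkoxide.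

Step 13
Reactants: 21 (3R,5S,6R,8S,9R,10R)-3-[tert-butyl(dimethyl)silyl]oxy-8-hydroxy-13-(trifluoromethanesulfonyloxy)-14,15-dinorlabd-13(16)-en-6-yl acetate; 22 tributyl(vinyl)stannane
Product: 23 (3R,5S,6R,8S,9R,10R)-3-[tert-butyl(dimethyl)silyl]oxy-8-hydroxylabda-13(16),14-dien-6-yl acetate
Conditions: Pd(PPh3)4 (5 mol %), LiCl (3 equiv), THF, 60 °C
Reagents that add atoms: none
Why: Stille coupling (oxidative addition of the enol triflate to zerovalent palladium, vinyl transfer from tin, reductive elimination) under neutral conditions should give the 2-substituted buta-1,3-diene without touching the acetate or the free tertiary alcohol.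

Step 14
Reactants: 23 (3R,5S,6R,8S,9R,10R)-3-[tert-butyl(dimethyl)silyl]oxy-8-hydroxylabda-13(16),14-dien-6-yl acetate
Product: 24 (3R,5S,6R,8S,9R,10R)-3,8-dihydroxylabda-13(16),14-dien-6-yl acetate
Conditions: Bu4NF, AcOH (1:1), THF, 45 °C
Reagents that add atoms: none
Why: Fluoride-induced desilylation under buffered, non-acidic conditions should free the C3 alcohol while sparing the acetate and the acid-sensitive tertiary alcohol and diene.

**Compound list**

1 | methacrolein (2-methylprop-2-enal) | C=C(C)C=O | starting material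
2 | isopropenylmagnesium bromide (prop-1-en-2-ylmagnesium bromide) | C=C(C)[Mg]Br | starting material
3 | 2,4-dimethylpenta-1,4-dien-3-ol | C=C(C)C(O)C(C)=C | intermediate
4 | triethyl orthoacetate | CC(OCC)(OCC)OCC | starting material
5 | 3-[(1-ethoxyethenyl)oxy]-2,4-dimethylpenta-1,4-diene (ketene acetal) | C=C(OCC)OC(C(C)=C)C(C)=C | intermediate
6 | ethyl (4E)-4,6-dimethylhepta-4,6-dienoate | CCOC(=O)CC/C(C)=C/C(C)=C | intermediate
7 | (4E)-4,6-dimethylhepta-4,6-dienal | O=CCC/C(C)=C/C(C)=C | intermediate
8 | 1-methoxy-2-methyl-1-(trimethylsilyloxy)prop-1-ene | COC(O[Si](C)(C)C)=C(C)C | starting material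
9 | methyl (3R,6E)-3-hydroxy-2,2,6,8-tetramethylnona-6,8-dienoate | COC(=O)C(C)(C)[C@H](O)CC/C(C)=C/C(C)=C | intermediate
10 | methyl (3R,6E)-3-[tert-butyl(dimethyl)silyl]oxy-2,2,6,8-tetramethylnona-6,8-dienoate | COC(=O)C(C)(C)[C@H](O[Si](C)(C)C(C)(C)C)CC/C(C)=C/C(C)=C | intermediate
11 | (3R,6E)-3-[tert-butyl(dimethyl)silyl]oxy-2,2,6,8-tetramethylnona-6,8-dienal | O=CC(C)(C)[C@H](O[Si](C)(C)C(C)(C)C)CC/C(C)=C/C(C)=C | intermediate
12 | dimethyl (2-oxopropyl)phosphonate | CC(=O)CP(=O)(OC)OC | starting material
13 | (3E,6R,9E)-6-[tert-butyl(dimethyl)silyl]oxy-5,5,9,11-tetramethyldodeca-3,9,11-trien-2-one | CC(=O)/C=C/C(C)(C)[C@H](O[Si](C)(C)C(C)(C)C)CC/C(C)=C/C(C)=C | intermediate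
14 | 1-[(1R,4aS,7R,8aS)-7-[tert-butyl(dimethyl)silyl]oxy-3,4a,8,8-tetramethyl-1,2,4a,5,6,7,8,8a-octahydronaphthalen-1-yl]ethan-1-one (trans-fused; acetyl equatorial on C6, silyloxy equatorial on C3, C8=C9 alkene) | CC1=C[C@]2(C)CC[C@@H](O[Si](C)(C)C(C)(C)C)C(C)(C)[C@H]2[C@H](C(C)=O)C1 | intermediate
15 | (1R,4aS,7R,8aS)-7-[tert-butyl(dimethyl)silyl]oxy-3,4a,8,8-tetramethyl-1,2,4a,5,6,7,8,8a-octahydronaphthalen-1-yl acetate | CC1=C[C@]2(C)CC[C@@H](O[Si](C)(C)C(C)(C)C)C(C)(C)[C@H]2[C@H](OC(C)=O)C1 | intermediate
16 | but-3-en-2-one | C=CC(C)=O | starting material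
17 | (3R,5S,6R,9S,10S)-3-[tert-butyl(dimethyl)silyl]oxy-13-oxo-14,15-dinorlabd-8(17)-en-6-yl acetate (3-oxobutyl chain on C9 axial, anti to the angular methyl) | CC(=O)CC[C@@H]1[C@]2(C)CC[C@@H](O[Si](C)(C)C(C)(C)C)C(C)(C)[C@H]2[C@H](OC(C)=O)CC1=C | intermediate
18 | (3R,5S,6R,8S,9R,10R)-3-[tert-butyl(dimethyl)silyl]oxy-8,13-epoxy-13-methoxy-17-(trifluoroacetoxymercurio)-14,15-dinorlabdan-6-yl acetate (cis-fused cyclic ketal, epimers at C13) | COC1(C)CC[C@@H]2[C@]3(C)CC[C@@H](O[Si](C)(C)C(C)(C)C)C(C)(C)[C@H]3[C@H](OC(C)=O)C[C@]2(C[Hg]OC(=O)C(F)(F)F)O1 | intermediate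
19 | (3R,5S,6R,8S,9R,10R)-3-[tert-butyl(dimethyl)silyl]oxy-8,13-epoxy-13-methoxy-14,15-dinorlabdan-6-yl acetate (cis-fused cyclic methyl ketal, epimers at C13) | COC1(C)CC[C@@H]2[C@]3(C)CC[C@@H](O[Si](C)(C)C(C)(C)C)C(C)(C)[C@H]3[C@H](OC(C)=O)C[C@]2(C)O1 | intermediate
20 | (3R,5S,6R,8S,9R,10R)-3-[tert-butyl(dimethyl)silyl]oxy-8-hydroxy-13-oxo-14,15-dinorlabdan-6-yl acetate | CC(=O)CC[C@@H]1[C@]2(C)CC[C@@H](O[Si](C)(C)C(C)(C)C)C(C)(C)[C@H]2[C@H](OC(C)=O)C[C@]1(C)O | intermediate
21 | (3R,5S,6R,8S,9R,10R)-3-[tert-butyl(dimethyl)silyl]oxy-8-hydroxy-13-(trifluoromethanesulfonyloxy)-14,15-dinorlabd-13(16)-en-6-yl acetate | C=C(OS(=O)(=O)C(F)(F)F)CC[C@@H]1[C@]2(C)CC[C@@H](O[Si](C)(C)C(C)(C)C)C(C)(C)[C@H]2[C@H](OC(C)=O)C[C@]1(C)O | intermediate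
22 | tributyl(vinyl)stannane | C=C[Sn](CCCC)(CCCC)CCCC | starting material
23 | (3R,5S,6R,8S,9R,10R)-3-[tert-butyl(dimethyl)silyl]oxy-8-hydroxylabda-13(16),14-dien-6-yl acetate | C=CC(=C)CC[C@@H]1[C@]2(C)CC[C@@H](O[Si](C)(C)C(C)(C)C)C(C)(C)[C@H]2[C@H](OC(C)=O)C[C@]1(C)O | intermediate
24 | CNP0351600.2, (3R,5S,6R,8S,9R,10R)-3,8-dihydroxylabda-13(16),14-dien-6-yl acetate | C=CC(=C)CC[C@@H]1[C@]2(C)CC[C@@H](O)C(C)(C)[C@H]2[C@H](OC(C)=O)C[C@]1(C)O | target

**Step count and risks**

Total step count: 14. Longest linear sequence: 14 steps (from methacrolein).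

Most likely to fail:

1. Step 8. Bond formation between the neopentyl dienophile carbon C5 and the disubstituted diene terminus C10 may be slow, the Lewis acid may degrade the electron-rich diene by cationic oligomerisation, and the C3 silyloxy group may give incomplete facial control. The fallback changes the activation to iminium catalysis with catalyst-controlled facial selectivity. It sets out from aldehyde 11: Wittig olefination with (triphenylphosphoranylidene)acetaldehyde (toluene, 80 °C) should give (2E,5R,8E)-5-[tert-butyl(dimethyl)silyl]oxy-4,4,8,10-tetramethylundeca-2,8,10-trienal F1. The perchlorate salt of 5-benzyl-2-tert-butyl-3-methylimidazolidin-4-one (the enantiomer matched to C3; MeCN–H2O, 0 °C) should then promote the endo intramolecular Diels–Alder reaction of the derived unsaturated iminium ion to (1R,4aS,7R,8aS)-7-[tert-butyl(dimethyl)silyl]oxy-3,4a,8,8-tetramethyl-1,2,4a,5,6,7,8,8a-octahydronaphthalene-1-carbaldehyde F2. Addition of MeMgBr (THF, −78 °C) gives the carbinol epimers F3, and Dess–Martin oxidation comes back to the route at ketone 14.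

2. Step 10. Attack at C9, which lies next to the quaternary C10, may be slow, so that polymerisation of the enone or a second, intramolecular carbonyl-ene cyclisation of the adduct takes over. The fallback replaces the stepwise ene and oxymercuration sequence by one hetero-Diels–Alder reaction that forms C9–C11 and C8–O together. It sets out from acetate 15: Meldrum's acid, paraformaldehyde and ethylenediammonium diacetate (cat., MeCN, 60 °C) generate 5-methylidene Meldrum's acid, which should add as a 1-oxadiene across C8=C9 (CH2 to C9, O to C8, both from the face anti to the angular methyl) to give the pyrano-fused 2,2-dimethyl-1,3-dioxin-4-one cycloadduct F5. Heating in pyridine–H2O (90 °C) should hydrolyse and decarboxylate it to the cis-fused δ-lactone (3R,5S,6R,8S,9R,10R)-3-[tert-butyl(dimethyl)silyl]oxy-14,15,16-trinorlabdan-13,8-olid-6-yl acetate F6. MeLi (1.05 equiv, THF, −78 °C) should add once to the lactone and come back to the route at hydroxy ketone 20, so that steps 10 and 11 are both bypassed.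

3. Step 9. Addition of the silyl peroxide to the hindered acyclic ketone may be slow, leaving time for alkene isomerisation or loss of the silyl ether under the silyl triflate. The fallback accepts oxidation of the alkene and repairs it afterwards. It sets out from ketone 14: CF3CO3H (from (CF3CO)2O and urea–H2O2; Na2HPO4, CH2Cl2, 0 °C) should effect Baeyer–Villiger oxidation and epoxidation together to give the 8,9-epoxy acetate F4 (epoxide on the face opposite the angular methyl). Stereospecific deoxygenation with PPh3 and CH3ReO3 (cat., benzene, rt → 50 °C) comes back to the route at acetate 15.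

**Further compounds**

F1 | step 8 | (2E,5R,8E)-5-[tert-butyl(dimethyl)silyl]oxy-4,4,8,10-tetramethylundeca-2,8,10-trienal | O=C/C=C/C(C)(C)[C@H](O[Si](C)(C)C(C)(C)C)CC/C(C)=C/C(C)=C
F2 | step 8 | (1R,4aS,7R,8aS)-7-[tert-butyl(dimethyl)silyl]oxy-3,4a,8,8-tetramethyl-1,2,4a,5,6,7,8,8a-octahydronaphthalene-1-carbaldehyde | CC1=C[C@]2(C)CC[C@@H](O[Si](C)(C)C(C)(C)C)C(C)(C)[C@H]2[C@H](C=O)C1
F3 | step 8 | 1-[(1R,4aS,7R,8aS)-7-[tert-butyl(dimethyl)silyl]oxy-3,4a,8,8-tetramethyl-1,2,4a,5,6,7,8,8a-octahydronaphthalen-1-yl]ethan-1-ol (carbinol epimers) | CC1=C[C@]2(C)CC[C@@H](O[Si](C)(C)C(C)(C)C)C(C)(C)[C@H]2[C@H](C(C)O)C1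
F4 | step 9 | 8,9-epoxide of acetate 15 (epoxide oxygen anti to the angular methyl) | C[C@@]12O[C@@H]1[C@]3(C)CC[C@@H](O[Si](C)(C)C(C)(C)C)C(C)(C)[C@H]3[C@H](OC(C)=O)C2
F5 | step 10 | hetero-Diels–Alder adduct of acetate 15 with 5-methylidene Meldrum's acid (cis-fused pyrano-1,3-dioxin-4-one) | O=C1OC(C)(C)OC2=C1C[C@@H]1[C@]3(C)CC[C@@H](O[Si](C)(C)C(C)(C)C)C(C)(C)[C@H]3[C@H](OC(C)=O)C[C@]1(C)O2
F6 | step 10 | (3R,5S,6R,8S,9R,10R)-3-[tert-butyl(dimethyl)silyl]oxy-14,15,16-trinorlabdan-13,8-olid-6-yl acetate (cis-fused δ-lactone) | O=C1CC[C@@H]2[C@]3(C)CC[C@@H](O[Si](C)(C)C(C)(C)C)C(C)(C)[C@H]3[C@H](OC(C)=O)C[C@]2(C)O1
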